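Before reading this flask, set it beside its neighbour, the same charge read earlier at 8.0 s: carry one number that serves both.

    X + Q ⇌ X.Q (K1 = 89.7 M⁻¹, k1 = 29200 M⁻¹ s⁻¹)
    X.Q ⇌ G (K2 = 1.24, k2 = 3410 s⁻¹)
    G → Q + L (k3 = 3110 s⁻¹)
    2 Q → Q2 (k4 = 6060 M⁻¹ s⁻¹)
X 33 mM; Q 21 µM; time 12 s
- the state of affairs at 12 s: stopped, and by what, or still going (all of X has reacted / it is still moving / forward and back rates have come level / no working catalyst is left)
- L at 12 s, in percent of the X charged
- two of one species on the left: rate k times its square, two consumed each time
- the reaction counts as stopped when no species that holds the X changes by six tenths of a point or more over the second half of the time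
- run time (flask): 12 s

Turn the question round. To count as stopped, X must fall by less than 0.6 points between half time and the end, so reckon that fall. Take X.Q and G as steady. X.Q then goes on through G at 1810 s⁻¹, and free Q removes X with the constant e = 24700 M⁻¹ s⁻¹, pseudo-first-order in X at any given Q. Let Q run down by dimerisation as if nothing were bound: its first half-life is τ = 3.93 s, and it falls as one over (one plus t/τ). Integrating gives X left, as a fraction of the charge, as (one plus t/τ) raised to the power −n, where n = 2.04, e over two times 6060 M⁻¹ s⁻¹: the turnover-to-death ratio. This reckoning puts X at 15.1% at half time and 5.74% at the end, a fall of 9.3 percentage points, so the flask is still moving, with L at 94.3%.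

The forecast says it is still moving, with L at 94.4%: “dimerisation slows the reaction without killing it”.

The simulation gives it is still moving, with L at 94.5%. In this flask at 12.0 s, step one relaxes with a half-life of 0.00183 s, far shorter than the 4.71 s of the slowest mode, and Q stands at 29.7% of the catalyst against 69.1% as Q2. Read back from the X left, n comes to 2.07, beside the 2.04 reckoned. In the neighbour flask, n gives L 89.6% at 8.0 s, and that flask reads 88.7%.

The rate constants stand for no real mixture; the rest is arithmetic.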